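**Retrosynthetic overview**
- The target is opened at the end by three functional-group operations: phenol MOM removal, C5–Br → C5–CHO (Br/Li exchange, DMF), and removal of a C4 carbonyl. This leads back to an (R)-5-bromo-2,2-disubstituted chroman-4-one.
- The C2 stereocentre is the only one. It is set by a Cu-catalysed asymmetric 1,4-addition of AlMe3 to a 2-alkyl-5-bromochromone. The precedent is a single substrate class, so this is the least certain step.
- The chromone comes from acid cyclodehydration of an aryl 1,3-diketone. The diketone is made by an intermolecular Claisen condensation (C3–C2 bond) between the enolate of a fully substituted o-hydroxyacetophenone and ethyl farnesylacetate, which joins the arene to the whole side chain.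
- The acetophenone comes from 2,5-dimethoxytoluene: bromination para to methyl, lithiation between Br and OMe, acetaldehyde, oxidation, demethylation, mono-MOM. The ester comes from (2E,6E)-farnesol: bromide, malonate alkylation, Krapcho.
- Ring order: the benzene ring is bought; the pyran ring is the only ring formed (chromone, step 10).

Assumption: commercial (2E,6E)-farnesol carries the side-chain geometry unchanged, and the ligand antipode in step 12 is the one that gives 2R (checked by chiral HPLC on 18).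

**Route**

Step 1
Reactants: 1 2,5-dimethoxytoluene
Product: 2 1-bromo-2,5-dimethoxy-4-methylbenzene
Conditions: NBS (1.05 equiv), MeCN, 0 °C → rt
Reagents that add atoms: N-bromosuccinimide, O=C1CCC(=O)N1Br
Why: Electrophilic aromatic bromination goes to the position para to methyl and ortho to OMe, the most activated and least hindered site.

Step 2
Reactants: 2 1-bromo-2,5-dimethoxy-4-methylbenzene; 3 acetaldehyde
Product: 5 1-(2-bromo-3,6-dimethoxy-5-methylphenyl)ethan-1-ol (racemic), via aryllithium 4 (not isolated)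
Conditions: LDA (1.2 equiv), THF, −78 °C, 1 h; MeCHO (2 equiv), −78 °C; H2O
Reagents that add atoms: none
Why: Directed ortho-lithiation removes the only C–H flanked by both Br and OMe (LDA avoids Br/Li exchange, −78 °C avoids aryne formation), and the aryllithium adds 1,2 to acetaldehyde; the racemic carbinol centre is destroyed in step 3.

Step 3
Reactants: 5 1-(2-bromo-3,6-dimethoxy-5-methylphenyl)ethan-1-ol
Product: 6 1-(2-bromo-3,6-dimethoxy-5-methylphenyl)ethan-1-one
Conditions: Dess–Martin periodinane (1.3 equiv), NaHCO3, CH2Cl2, rt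
Reagents that add atoms: none
Why: Dess–Martin oxidation of a hindered secondary benzylic alcohol to the aryl methyl ketone under neutral conditions.

Step 4
Reactants: 6 1-(2-bromo-3,6-dimethoxy-5-methylphenyl)ethan-1-one
Product: 7 1-(2-bromo-3,6-dihydroxy-5-methylphenyl)ethan-1-one
Conditions: BBr3 (3 equiv), CH2Cl2, −78 °C → rt; H2O
Reagents that add atoms: none
Why: Lewis-acid O-demethylation of both aryl methyl ethers; the aryl bromide and ketone are inert to BBr3.

Step 5
Reactants: 7 1-(2-bromo-3,6-dihydroxy-5-methylphenyl)ethan-1-one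
Product: 8 1-[2-bromo-6-hydroxy-3-(methoxymethoxy)-5-methylphenyl]ethan-1-one
Conditions: MOMCl (1.1 equiv), iPr2NEt (1.5 equiv), CH2Cl2, 0 °C
Reagents that add atoms: chloromethyl methyl ether, COCCl
Why: Selective O-alkylation (acetal protection) of the phenol that is not hydrogen-bonded to the acetyl group; the chelated phenol stays free for the later ring closure.

Step 6
Reactants: 9 (2E,6E)-farnesol
Product: 10 (2E,6E)-farnesyl bromide
Conditions: PBr3 (0.4 equiv), Et2O, −10 °C; used crude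
Reagents that add atoms: phosphorus tribromide, BrP(Br)Br
Why: Conversion of a primary allylic alcohol to the bromide at low temperature keeps both trisubstituted alkenes E.

Step 7
Reactants: 10 (2E,6E)-farnesyl bromide; 11 diethyl malonate
Product: 12 diethyl 2-[(2E,6E)-3,7,11-trimethyldodeca-2,6,10-trien-1-yl]propanedioate
Conditions: NaH (1.1 equiv), diethyl malonate (2 equiv), THF, 0 °C → rt
Reagents that add atoms: none
Why: Malonic ester SN2 alkylation at the primary allylic carbon; excess malonate suppresses dialkylation and the alkene geometry is untouched.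

Step 8
Reactants: 12 diethyl 2-[(2E,6E)-3,7,11-trimethyldodeca-2,6,10-trien-1-yl]propanedioate
Product: 13 ethyl (4E,8E)-5,9,13-trimethyltetradeca-4,8,12-trienoate
Conditions: LiCl, H2O (2 equiv), DMSO, 160 °C
Reagents that add atoms: none
Why: Krapcho dealkoxycarbonylation removes one ester under neutral conditions and leaves the skipped triene in place.

Step 9
Reactants: 8 1-[2-bromo-6-hydroxy-3-(methoxymethoxy)-5-methylphenyl]ethan-1-one; 13 ethyl (4E,8E)-5,9,13-trimethyltetradeca-4,8,12-trienoate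
Product: 14 (6E,10E)-1-[2-bromo-6-hydroxy-3-(methoxymethoxy)-5-methylphenyl]-7,11,15-trimethylhexadeca-6,10,14-triene-1,3-dione
Conditions: LiHMDS (3.3 equiv), THF, −78 → 0 °C; 13 (1.2 equiv), 0 °C → rt, 16 h; 1 M HCl to pH 5, 0 °C
Reagents that add atoms: none
Why: Crossed Claisen condensation: the phenoxide/enolate dianion of the methyl ketone (its only enolisable site) acylates on carbon with the ester, and formation of the diketonate drives it to completion.

Step 10
Reactants: 14 (6E,10E)-1-[2-bromo-6-hydroxy-3-(methoxymethoxy)-5-methylphenyl]-7,11,15-trimethylhexadeca-6,10,14-triene-1,3-dione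
Product: 16 5-bromo-6-hydroxy-8-methyl-2-[(3E,7E)-4,8,12-trimethyltrideca-3,7,11-trien-1-yl]-4H-chromen-4-one, via chromone MOM ether 15 (not isolated)
Conditions: HCl (1.25 M in MeOH), THF co-solvent, rt → 40 °C, 3 h
Reagents that add atoms: none
Why: Acid-catalysed cyclodehydration of the o-hydroxyaryl 1,3-diketone forms the pyranone ring; the aryl MOM ether cannot survive this acid, so it is deliberately driven to complete cleavage to give one product.

Step 11
Reactants: 16 5-bromo-6-hydroxy-8-methyl-2-[(3E,7E)-4,8,12-trimethyltrideca-3,7,11-trien-1-yl]-4H-chromen-4-one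
Product: 15 5-bromo-6-(methoxymethoxy)-8-methyl-2-[(3E,7E)-4,8,12-trimethyltrideca-3,7,11-trien-1-yl]-4H-chromen-4-one
Conditions: MOMCl (1.5 equiv), iPr2NEt (2 equiv), CH2Cl2, 0 °C → rt
Reagents that add atoms: chloromethyl methyl ether, COCCl
Why: Phenol O-alkylation re-installs the MOM acetal, which tolerates AlMe3 and stabilises the ortho-aryllithium of step 15; done on the base-stable chromone, not on the base-sensitive chromanone.

Step 12
Reactants: 15 5-bromo-6-(methoxymethoxy)-8-methyl-2-[(3E,7E)-4,8,12-trimethyltrideca-3,7,11-trien-1-yl]-4H-chromen-4-one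
Product: 18 (2R)-5-bromo-6-(methoxymethoxy)-2,8-dimethyl-2-[(3E,7E)-4,8,12-trimethyltrideca-3,7,11-trien-1-yl]-2,3-dihydro-4H-chromen-4-one, via dimethylaluminium enolate 17 (not isolated)
Conditions: AlMe3 (2.5 equiv), CuTC (5 mol %), TADDOL-derived chiral phosphine–phosphite ligand (6 mol %), Et2O, −30 °C, 20 h; H2O/Rochelle salt, 0 °C
Reagents that add atoms: trimethylaluminium, C[Al](C)C
Why: Cu-catalysed asymmetric conjugate (1,4-) addition: the chiral Cu complex delivers methyl to one π-face of chromone C2 and creates the quaternary 2R centre; the neutral work-up avoids base-induced retro-oxa-Michael racemisation.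

Step 13
Reactants: 18 (2R)-5-bromo-6-(methoxymethoxy)-2,8-dimethyl-2-[(3E,7E)-4,8,12-trimethyltrideca-3,7,11-trien-1-yl]-2,3-dihydro-4H-chromen-4-one
Product: 19 N'-[(2R)-5-bromo-6-(methoxymethoxy)-2,8-dimethyl-2-[(3E,7E)-4,8,12-trimethyltrideca-3,7,11-trien-1-yl]-2,3-dihydro-4H-chromen-4-ylidene]-4-methylbenzenesulfonohydrazide
Conditions: TsNHNH2 (1.5 equiv), AcOH (10 mol %), 4 Å MS, EtOH, 75 °C
Reagents that add atoms: p-toluenesulfonyl hydrazide, Cc1ccc(cc1)S(=O)(=O)NN
Why: Hydrazone condensation at the aryl ketone under weakly acidic, base-free conditions, so C2 cannot epimerise by ring opening.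

Step 14
Reactants: 19 N'-[(2R)-5-bromo-6-(methoxymethoxy)-2,8-dimethyl-2-[(3E,7E)-4,8,12-trimethyltrideca-3,7,11-trien-1-yl]-2,3-dihydro-4H-chromen-4-ylidene]-4-methylbenzenesulfonohydrazide
Product: 21 (2R)-5-bromo-6-(methoxymethoxy)-2,8-dimethyl-2-[(3E,7E)-4,8,12-trimethyltrideca-3,7,11-trien-1-yl]-3,4-dihydro-2H-chromene, via C4 monoalkyl diazene 20 (not isolated)
Conditions: catecholborane (2.5 equiv), CHCl3, 0 °C → rt; NaOAc·3H2O (3 equiv), 60 °C, 1 h
Reagents that add atoms: none
Why: Caglioti/Kabalka reductive deoxygenation: hydride adds to C=N, sulfinate is eliminated and the diazene loses N2 to give CH2 without a carbocation or tin radical, so the triene, aryl bromide and C2 are untouched.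

Step 15
Reactants: 21 (2R)-5-bromo-6-(methoxymethoxy)-2,8-dimethyl-2-[(3E,7E)-4,8,12-trimethyltrideca-3,7,11-trien-1-yl]-3,4-dihydro-2H-chromene
Product: 23 (2R)-6-(methoxymethoxy)-2,8-dimethyl-2-[(3E,7E)-4,8,12-trimethyltrideca-3,7,11-trien-1-yl]-3,4-dihydro-2H-chromene-5-carbaldehyde, via aryllithium 22 (not isolated)
Conditions: n-BuLi (1.2 equiv), THF, −78 °C, 30 min; DMF (3 equiv), −78 → 0 °C; H2O
Reagents that add atoms: N,N-dimethylformamide, CN(C)C=O
Why: Bromine–lithium exchange followed by formylation with DMF puts the aldehyde exactly where bromine was placed in step 1, so the 5- versus 7-regiochemistry is fixed by construction.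

Step 16
Reactants: 23 (2R)-6-(methoxymethoxy)-2,8-dimethyl-2-[(3E,7E)-4,8,12-trimethyltrideca-3,7,11-trien-1-yl]-3,4-dihydro-2H-chromene-5-carbaldehyde
Product: 24 (2R)-6-hydroxy-2,8-dimethyl-2-[(3E,7E)-4,8,12-trimethyltrideca-3,7,11-trien-1-yl]-3,4-dihydro-2H-chromene-5-carbaldehyde (target)
Conditions: 3 M aq HCl/THF (1:4), rt → 40 °C
Reagents that add atoms: none
Why: Acetal hydrolysis of the MOM ether, which is made especially labile by the ortho-formyl group, under acid too mild to touch the trisubstituted alkenes or C2.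

**Compound list**

1 | 2,5-dimethoxytoluene | COc1ccc(OC)c(C)c1 | starting material
2 | 1-bromo-2,5-dimethoxy-4-methylbenzene | COc1cc(C)c(OC)cc1Br | intermediate
3 | acetaldehyde | CC=O | starting material
4 | (2-bromo-3,6-dimethoxy-5-methylphenyl)lithium | COc1cc(C)c(OC)c([Li])c1Br | intermediate
5 | 1-(2-bromo-3,6-dimethoxy-5-methylphenyl)ethan-1-ol (racemic) | COc1cc(C)c(OC)c(C(C)O)c1Br | intermediate
6 | 1-(2-bromo-3,6-dimethoxy-5-methylphenyl)ethan-1-one | COc1cc(C)c(OC)c(C(C)=O)c1Br | intermediate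
7 | 1-(2-bromo-3,6-dihydroxy-5-methylphenyl)ethan-1-one | Oc1cc(C)c(O)c(C(C)=O)c1Br | intermediate
8 | 1-[2-bromo-6-hydroxy-3-(methoxymethoxy)-5-methylphenyl]ethan-1-one | COCOc1cc(C)c(O)c(C(C)=O)c1Br | intermediate
9 | (2E,6E)-farnesol | CC(C)=CCC/C(C)=C/CC/C(C)=C/CO | starting material
10 | (2E,6E)-farnesyl bromide | CC(C)=CCC/C(C)=C/CC/C(C)=C/CBr | intermediate
11 | diethyl malonate | CCOC(=O)CC(=O)OCC | starting material
12 | diethyl 2-[(2E,6E)-3,7,11-trimethyldodeca-2,6,10-trien-1-yl]propanedioate | CC(C)=CCC/C(C)=C/CC/C(C)=C/CC(C(=O)OCC)C(=O)OCC | intermediate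
13 | ethyl (4E,8E)-5,9,13-trimethyltetradeca-4,8,12-trienoate | CC(C)=CCC/C(C)=C/CC/C(C)=C/CCC(=O)OCC | intermediate
14 | (6E,10E)-1-[2-bromo-6-hydroxy-3-(methoxymethoxy)-5-methylphenyl]-7,11,15-trimethylhexadeca-6,10,14-triene-1,3-dione | CC(C)=CCC/C(C)=C/CC/C(C)=C/CCC(=O)CC(=O)c1c(O)c(C)cc(OCOC)c1Br | intermediate
15 | 5-bromo-6-(methoxymethoxy)-8-methyl-2-[(3E,7E)-4,8,12-trimethyltrideca-3,7,11-trien-1-yl]-4H-chromen-4-one | CC(C)=CCC/C(C)=C/CC/C(C)=C/CCC1=CC(=O)c2c(Br)c(OCOC)cc(C)c2O1 | intermediate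
16 | 5-bromo-6-hydroxy-8-methyl-2-[(3E,7E)-4,8,12-trimethyltrideca-3,7,11-trien-1-yl]-4H-chromen-4-one | CC(C)=CCC/C(C)=C/CC/C(C)=C/CCC1=CC(=O)c2c(Br)c(O)cc(C)c2O1 | intermediate
17 | dimethylaluminium enolate of 18: [(2R)-5-bromo-6-(methoxymethoxy)-2,8-dimethyl-2-[(3E,7E)-4,8,12-trimethyltrideca-3,7,11-trien-1-yl]-2H-chromen-4-yl]oxy(dimethyl)alumane | CC(C)=CCC/C(C)=C/CC/C(C)=C/CC[C@]1(C)C=C(O[Al](C)C)c2c(Br)c(OCOC)cc(C)c2O1 | intermediate
18 | (2R)-5-bromo-6-(methoxymethoxy)-2,8-dimethyl-2-[(3E,7E)-4,8,12-trimethyltrideca-3,7,11-trien-1-yl]-2,3-dihydro-4H-chromen-4-one | CC(C)=CCC/C(C)=C/CC/C(C)=C/CC[C@]1(C)CC(=O)c2c(Br)c(OCOC)cc(C)c2O1 | intermediate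
19 | tosylhydrazone of 18 (C=N geometry immaterial) | CC(C)=CCC/C(C)=C/CC/C(C)=C/CC[C@]1(C)CC(=NNS(=O)(=O)c3ccc(C)cc3)c2c(Br)c(OCOC)cc(C)c2O1 | intermediate
20 | (2R,4RS)-5-bromo-4-diazenyl-6-(methoxymethoxy)-2,8-dimethyl-2-[(3E,7E)-4,8,12-trimethyltrideca-3,7,11-trien-1-yl]-3,4-dihydro-2H-chromene | CC(C)=CCC/C(C)=C/CC/C(C)=C/CC[C@]1(C)CC(N=N)c2c(Br)c(OCOC)cc(C)c2O1 | intermediate
21 | (2R)-5-bromo-6-(methoxymethoxy)-2,8-dimethyl-2-[(3E,7E)-4,8,12-trimethyltrideca-3,7,11-trien-1-yl]-3,4-dihydro-2H-chromene | CC(C)=CCC/C(C)=C/CC/C(C)=C/CC[C@]1(C)CCc2c(Br)c(OCOC)cc(C)c2O1 | intermediate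
22 | [(2R)-6-(methoxymethoxy)-2,8-dimethyl-2-[(3E,7E)-4,8,12-trimethyltrideca-3,7,11-trien-1-yl]-3,4-dihydro-2H-chromen-5-yl]lithium | CC(C)=CCC/C(C)=C/CC/C(C)=C/CC[C@]1(C)CCc2c([Li])c(OCOC)cc(C)c2O1 | intermediate
23 | (2R)-6-(methoxymethoxy)-2,8-dimethyl-2-[(3E,7E)-4,8,12-trimethyltrideca-3,7,11-trien-1-yl]-3,4-dihydro-2H-chromene-5-carbaldehyde | CC(C)=CCC/C(C)=C/CC/C(C)=C/CC[C@]1(C)CCc2c(C=O)c(OCOC)cc(C)c2O1 | intermediate
24 | (2R)-6-hydroxy-2,8-dimethyl-2-[(3E,7E)-4,8,12-trimethyltrideca-3,7,11-trien-1-yl]-3,4-dihydro-2H-chromene-5-carbaldehyde | CC(C)=CCC/C(C)=C/CC/C(C)=C/CC[C@]1(C)CCc2c(C=O)c(O)cc(C)c2O1 | target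

**Totals and risk**

Total step count: 16. Longest linear sequence: 13 (steps 1–5, then 9–16); the side-chain branch is steps 6–8.

Most likely to fail, with fallbacks:

Step 12 (asymmetric conjugate methylation). Reactivity and enantioselectivity at a 2-alkylchromone with a peri-bromine are the least certain point of the route. The fallback sets out from 15 and comes back at 18. Methyl is added without chiral control (AlMe3, CuTC, PPh3, Et2O, −30 °C) through the racemic dimethylaluminium enolate F3 to the racemic chromanone rac-5-bromo-6-(methoxymethoxy)-2,8-dimethyl-2-[(3E,7E)-4,8,12-trimethyltrideca-3,7,11-trien-1-yl]chroman-4-one F4. F4 is then resolved by preparative chiral SFC on an amylose carbamate phase, which delivers 18 and leaves the (2S)-chromanone F5 as the discarded antipode.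

Step 13 (hydrazone formation, and with it the C4 deoxygenation). The carbonyl is a vinylogous ester flanked by the peri-bromine and may condense slowly. The fallback sets out from 18 and comes back at 21, bypassing 19 and step 14. NaBH4 (MeOH/THF, 0 °C) gives the (2R,4RS)-chroman-4-ol F6. MsCl/Et3N (CH2Cl2, 0 °C) forms the benzylic mesylate F7, which is not isolated and eliminates with DBU to the (2R)-2H-chromene F8. Hydrogenation with RhCl(PPh3)3 (10 mol %) under 1 atm H2 in benzene/EtOH then saturates only the cis-disubstituted C3=C4 bond, sparing the trisubstituted alkenes and the aryl bromide.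

Step 9 (Claisen condensation). The di-ortho-substituted acetophenone enolate is hindered and the ester is enolisable, so ester self-condensation may compete. The fallback sets out from 13 and 8 and comes back at 14. Saponification of 13 (LiOH, THF/MeOH/H2O, then dilute acid) gives (4E,8E)-5,9,13-trimethyltetradeca-4,8,12-trienoic acid F1. DCC/DMAP esterification of the free phenol of 8 with F1 gives 2-acetyl-3-bromo-4-(methoxymethoxy)-6-methylphenyl (4E,8E)-5,9,13-trimethyltetradeca-4,8,12-trienoate F2. KOtBu in THF (0 °C → rt) then effects the intramolecular Baker–Venkataraman O→C acyl shift to diketone 14.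

**Further compounds**

F1 | step 9 | (4E,8E)-5,9,13-trimethyltetradeca-4,8,12-trienoic acid | CC(C)=CCC/C(C)=C/CC/C(C)=C/CCC(=O)O
F2 | step 9 | 2-acetyl-3-bromo-4-(methoxymethoxy)-6-methylphenyl (4E,8E)-5,9,13-trimethyltetradeca-4,8,12-trienoate | CC(C)=CCC/C(C)=C/CC/C(C)=C/CCC(=O)Oc1c(C)cc(OCOC)c(Br)c1C(C)=O
F3 | step 12 | racemic dimethylaluminium enolate of F4 | CC(C)=CCC/C(C)=C/CC/C(C)=C/CCC1(C)C=C(O[Al](C)C)c2c(Br)c(OCOC)cc(C)c2O1
F4 | step 12 | rac-5-bromo-6-(methoxymethoxy)-2,8-dimethyl-2-[(3E,7E)-4,8,12-trimethyltrideca-3,7,11-trien-1-yl]chroman-4-one | CC(C)=CCC/C(C)=C/CC/C(C)=C/CCC1(C)CC(=O)c2c(Br)c(OCOC)cc(C)c2O1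
F5 | step 12 | (2S)-5-bromo-6-(methoxymethoxy)-2,8-dimethyl-2-[(3E,7E)-4,8,12-trimethyltrideca-3,7,11-trien-1-yl]chroman-4-one | CC(C)=CCC/C(C)=C/CC/C(C)=C/CC[C@@]1(C)CC(=O)c2c(Br)c(OCOC)cc(C)c2O1
F6 | step 13 | (2R,4RS)-5-bromo-6-(methoxymethoxy)-2,8-dimethyl-2-[(3E,7E)-4,8,12-trimethyltrideca-3,7,11-trien-1-yl]chroman-4-ol | CC(C)=CCC/C(C)=C/CC/C(C)=C/CC[C@]1(C)CC(O)c2c(Br)c(OCOC)cc(C)c2O1
F7 | step 13 | (2R,4RS)-5-bromo-6-(methoxymethoxy)-2,8-dimethyl-2-[(3E,7E)-4,8,12-trimethyltrideca-3,7,11-trien-1-yl]chroman-4-yl methanesulfonate | CC(C)=CCC/C(C)=C/CC/C(C)=C/CC[C@]1(C)CC(OS(C)(=O)=O)c2c(Br)c(OCOC)cc(C)c2O1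
F8 | step 13 | (2R)-5-bromo-6-(methoxymethoxy)-2,8-dimethyl-2-[(3E,7E)-4,8,12-trimethyltrideca-3,7,11-trien-1-yl]-2H-chromene | CC(C)=CCC/C(C)=C/CC/C(C)=C/CC[C@]1(C)C=Cc2c(Br)c(OCOC)cc(C)c2O1
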